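## Retrosynthetic overview
1. Target 22 comes from 21 by hydrogenolysis of two benzyl ethers. 21 comes from the 5,6,7,8-tetramethoxyflavone 19 by carbonyl-directed cleavage of the peri 5-OMe only.
2. Ring C is the only ring built and is closed last, by O1–C2 closure and dehydrogenation of the 2'-hydroxychalcone 16.
3. The key C–C bond (future C2–C3) comes from an intermolecular Claisen–Schmidt aldol condensation of acetophenone 12 with aldehyde 14.
4. 12 comes from Fries acylation at the single free position of 2,3,4,5-tetramethoxyphenol 9. 9 comes from 2,3,4-trimethoxybenzaldehyde 1 by two CHO→OH (Dakin) cycles.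
5. 14 comes from protocatechualdehyde 13. Rings A and B are bought as benzenes.

Assumption: sideritiflavone has no stereocentre or stereoaxis, so it is one achiral compound and needs no enantiocontrol; simple salts (phenoxides, enolates) of numbered compounds are not numbered separately.

## Route

Step 1
Reactants: 1 2,3,4-trimethoxybenzaldehyde
Product: 3 2,3,4-trimethoxyphenol, via 2,3,4-trimethoxyphenyl formate 2 (not isolated)
Conditions: 30% H2O2 (1.3 equiv), cat. H2SO4, MeOH, rt, 16 h
Reagents that add atoms: hydrogen peroxide, OO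
Why: In this acid-catalysed Dakin (Baeyer–Villiger type) oxidation the aryl group, activated by ortho and para OMe, migrates to oxygen, and the formate is methanolysed in situ; no stereocentre is formed.

Step 2
Reactants: 3 2,3,4-trimethoxyphenol
Product: 4 1,2,3,4-tetramethoxybenzene
Conditions: MeI (1.5 equiv), K2CO3 (2 equiv), acetone, reflux, N2
Reagents that add atoms: iodomethane, CI
Why: This is a Williamson ether synthesis, a clean SN2 O-methylation of the only acidic site.

Step 3
Reactants: 4 1,2,3,4-tetramethoxybenzene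
Product: 7 2,3,4,5-tetramethoxybenzaldehyde, via tetramethoxyphenyllithium 5 (not isolated), via lithium hemiaminal alkoxide 6 (not isolated)
Conditions: n-BuLi (1.2 equiv), TMEDA (1.2 equiv), THF, 0 °C, 2 h; DMF (2 equiv), 0 °C to rt; 1 M HCl
Reagents that add atoms: N,N-dimethylformamide, CN(C)C=O
Why: In this directed ortho-metalation the two remaining ring C–H bonds are equivalent and each lies next to an OMe, so one aryllithium forms and DMF formylates it without any Lewis acid that could demethylate.

Step 4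
Reactants: 7 2,3,4,5-tetramethoxybenzaldehyde
Product: 9 2,3,4,5-tetramethoxyphenol, via 2,3,4,5-tetramethoxyphenyl formate 8 (not isolated)
Conditions: 30% H2O2 (1.15 equiv), cat. H2SO4, MeOH, 0 °C to rt, N2
Reagents that add atoms: hydrogen peroxide, OO
Why: This second acid-catalysed Dakin oxidation again has OMe ortho and para to CHO to favour aryl migration, and the non-basic medium protects the very electron-rich phenol from air oxidation.

Step 5
Reactants: 9 2,3,4,5-tetramethoxyphenol
Product: 12 1-(2-hydroxy-3,4,5,6-tetramethoxyphenyl)ethan-1-one, via 2,3,4,5-tetramethoxyphenyl acetate 10 (not isolated), via difluoroboron chelate 11 (not isolated)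
Conditions: Ac2O (2 equiv), BF3·OEt2 (3 equiv), 70 °C, 2 h; then H2O–MeOH, 50 °C
Reagents that add atoms: acetic anhydride, CC(=O)OC(C)=O
Why: O-acetylation is followed by a BF3-promoted Fries rearrangement to the only free ring carbon, which is ortho to the phenol, and the BF2 chelate blocks further acylation until it is hydrolysed.

Step 6
Reactants: 13 3,4-dihydroxybenzaldehyde
Product: 14 3,4-bis(benzyloxy)benzaldehyde
Conditions: BnBr (2.3 equiv), K2CO3 (3 equiv), DMF, 60 °C
Reagents that add atoms: benzyl bromide, BrCc1ccccc1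
Why: This Williamson double O-benzylation masks the base- and oxidant-sensitive catechol with groups that are removable under neutral conditions at the end.

Step 7
Reactants: 12 1-(2-hydroxy-3,4,5,6-tetramethoxyphenyl)ethan-1-one; 14 3,4-bis(benzyloxy)benzaldehyde
Product: 16 (E)-3-[3,4-bis(benzyloxy)phenyl]-1-(2-hydroxy-3,4,5,6-tetramethoxyphenyl)prop-2-en-1-one, via racemic aldol adduct 15 (not isolated)
Conditions: 50% aq KOH (10 equiv), EtOH–THF, rt, 24–48 h, N2; then ice/2 M HCl
Reagents that add atoms: none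
Why: In this Claisen–Schmidt crossed aldol condensation the aldehyde cannot enolise and the ketone has one enolisable CH3, and E1cB dehydration erases the racemic carbinol centre to give the more stable E-enone.

Step 8
Reactants: 16 (E)-3-[3,4-bis(benzyloxy)phenyl]-1-(2-hydroxy-3,4,5,6-tetramethoxyphenyl)prop-2-en-1-one
Product: 19 2-[3,4-bis(benzyloxy)phenyl]-5,6,7,8-tetramethoxy-4H-chromen-4-one, via racemic flavanone 17 (not isolated), via 3-iodoflavanone 18 (not isolated)
Conditions: I2 (0.1 equiv), DMSO, 120 °C, 3 h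
Reagents that add atoms: none
Why: In this I2/DMSO oxidative cyclisation, oxa-Michael closure gives the flavanone, alpha-iodination and loss of HI aromatise the pyranone, DMSO regenerates I2, and the transient C2/C3 stereocentres are erased.

Step 9
Reactants: 19 2-[3,4-bis(benzyloxy)phenyl]-5,6,7,8-tetramethoxy-4H-chromen-4-one
Product: 21 2-[3,4-bis(benzyloxy)phenyl]-5-hydroxy-6,7,8-trimethoxy-4H-chromen-4-one, via dichloroaluminium 5-phenolate chelate 20 (not isolated)
Conditions: anhydrous AlCl3 (5 equiv), MeCN, rt to 40 °C, TLC control; then 2 M HCl, 55 °C, 30 min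
Reagents that add atoms: none
Why: In this chelation-directed Lewis acid demethylation only the 5-OMe can form a six-membered Al chelate with C4=O, so chloride removes that methyl selectively, while MeCN-tempered AlCl3 leaves the other OMe and OBn groups intact.

Step 10
Reactants: 21 2-[3,4-bis(benzyloxy)phenyl]-5-hydroxy-6,7,8-trimethoxy-4H-chromen-4-one
Product: 22 sideritiflavone, 2-(3,4-dihydroxyphenyl)-5-hydroxy-6,7,8-trimethoxy-4H-chromen-4-one
Conditions: H2 (1 atm), 10% Pd/C, THF–MeOH 1:1, rt
Reagents that add atoms: none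
Why: Catalytic hydrogenolysis cleaves both benzyl aryl ethers under neutral conditions, and the conjugated flavone C2=C3 bond and the methyl ethers are inert at 1 atm and rt.

## Compound list
1 | 2,3,4-trimethoxybenzaldehyde | COc1ccc(C=O)c(OC)c1OC | starting material
2 | 2,3,4-trimethoxyphenyl formate | COc1ccc(OC=O)c(OC)c1OC | intermediate
3 | 2,3,4-trimethoxyphenol | COc1ccc(O)c(OC)c1OC | intermediate
4 | 1,2,3,4-tetramethoxybenzene | COc1ccc(OC)c(OC)c1OC | intermediate
5 | (2,3,4,5-tetramethoxyphenyl)lithium | [Li]c1cc(OC)c(OC)c(OC)c1OC | intermediate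
6 | lithium (dimethylamino)(2,3,4,5-tetramethoxyphenyl)methanolate, racemic | [Li+].[O-]C(N(C)C)c1cc(OC)c(OC)c(OC)c1OC | intermediate
7 | 2,3,4,5-tetramethoxybenzaldehyde | COc1cc(C=O)c(OC)c(OC)c1OC | intermediate
8 | 2,3,4,5-tetramethoxyphenyl formate | COc1cc(OC=O)c(OC)c(OC)c1OC | intermediate
9 | 2,3,4,5-tetramethoxyphenol | COc1cc(O)c(OC)c(OC)c1OC | intermediate
10 | 2,3,4,5-tetramethoxyphenyl acetate | COc1cc(OC(C)=O)c(OC)c(OC)c1OC | intermediate
11 | difluoroboron chelate of 12 | CC1=[O+][B-](F)(F)Oc2c(OC)c(OC)c(OC)c(OC)c21 | intermediate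
12 | 1-(2-hydroxy-3,4,5,6-tetramethoxyphenyl)ethan-1-one | CC(=O)c1c(O)c(OC)c(OC)c(OC)c1OC | intermediate
13 | 3,4-dihydroxybenzaldehyde | O=Cc1ccc(O)c(O)c1 | starting material
14 | 3,4-bis(benzyloxy)benzaldehyde | O=Cc1ccc(OCc2ccccc2)c(OCc2ccccc2)c1 | intermediate
15 | 3-[3,4-bis(benzyloxy)phenyl]-3-hydroxy-1-(2-hydroxy-3,4,5,6-tetramethoxyphenyl)propan-1-one, racemic | COc1c(O)c(C(=O)CC(O)c2ccc(OCc3ccccc3)c(OCc3ccccc3)c2)c(OC)c(OC)c1OC | intermediate
16 | (E)-3-[3,4-bis(benzyloxy)phenyl]-1-(2-hydroxy-3,4,5,6-tetramethoxyphenyl)prop-2-en-1-one | COc1c(O)c(C(=O)/C=C/c2ccc(OCc3ccccc3)c(OCc3ccccc3)c2)c(OC)c(OC)c1OC | intermediate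
17 | 2-[3,4-bis(benzyloxy)phenyl]-5,6,7,8-tetramethoxychroman-4-one, racemic | COc1c(OC)c(OC)c2c(c1OC)OC(c1ccc(OCc3ccccc3)c(OCc3ccccc3)c1)CC2=O | intermediate
18 | 2-[3,4-bis(benzyloxy)phenyl]-3-iodo-5,6,7,8-tetramethoxychroman-4-one, racemic | COc1c(OC)c(OC)c2c(c1OC)OC(c1ccc(OCc3ccccc3)c(OCc3ccccc3)c1)C(I)C2=O | intermediate
19 | 2-[3,4-bis(benzyloxy)phenyl]-5,6,7,8-tetramethoxy-4H-chromen-4-one | COc1c(OC)c(OC)c2c(=O)cc(-c3ccc(OCc4ccccc4)c(OCc4ccccc4)c3)oc2c1OC | intermediate
20 | dichloroaluminium 5-phenolate chelate of 21 | COc1c(OC)c(O[Al](Cl)Cl)c2c(=O)cc(-c3ccc(OCc4ccccc4)c(OCc4ccccc4)c3)oc2c1OC | intermediate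
21 | 2-[3,4-bis(benzyloxy)phenyl]-5-hydroxy-6,7,8-trimethoxy-4H-chromen-4-one | COc1c(OC)c(O)c2c(=O)cc(-c3ccc(OCc4ccccc4)c(OCc4ccccc4)c3)oc2c1OC | intermediate
22 | sideritiflavone (achiral) | COc1c(OC)c(O)c2c(=O)cc(-c3ccc(O)c(O)c3)oc2c1OC | target

## Step count and risks
Total step count: 10. Longest linear sequence: 9 (steps 1–5 and 7–10). Step 6 is the side branch.

The three steps most likely to fail are 4, 7 and 9.

**Step 4.**
- Risk: the tetra-alkoxyphenol 9 is easily over-oxidised to a methoxyquinone, and some aldehyde may end up as the benzoate.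
- Fallback: it sets out from 4 and comes back at 9, replacing the formyl detour with an ipso-hydroxylation of boron.
- Lithiate 4 to 5 as before and trap it with B(OMe)3 at −78 °C to rt, giving dimethyl (2,3,4,5-tetramethoxyphenyl)boronate F1.
- Hydrolyse with 1 M HCl to (2,3,4,5-tetramethoxyphenyl)boronic acid F2.
- Oxidise F2 with H2O2 in THF/aq NaHCO3 at 0 °C for a few minutes to give 9.

**Step 7.**
- Risk: the di-ortho-substituted ketone enolate is sluggish, and chalcone/flavanone mixtures or Cannizzaro loss of 14 can lower the yield. Flavanone 17 in the crude product does no harm, because step 8 also oxidises it to 19.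
- Fallback: it sets out from 12 and 14 and comes back at 19, replacing the aldol with an intermolecular crossed Claisen C-acylation, so no oxidation is needed.
- Oxidise 14 under Pinnick conditions (NaClO2, NaH2PO4, 2-methyl-2-butene, t-BuOH/H2O) to 3,4-bis(benzyloxy)benzoic acid F3.
- Convert F3 with (COCl)2 and cat. DMF in CH2Cl2 into 3,4-bis(benzyloxy)benzoyl chloride F4.
- Turn 12 into its dilithio phenoxide–enolate with LiHMDS (4 equiv, THF, −78 °C) and acylate it with F4. This gives 1-[3,4-bis(benzyloxy)phenyl]-3-(2-hydroxy-3,4,5,6-tetramethoxyphenyl)propane-1,3-dione F5.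
- Cyclodehydrate F5 with cat. p-TsOH in refluxing toluene (Dean–Stark) to give 19.

**Step 9.**
- Risk: AlCl3 may partly cleave the catechol benzyl ethers, or attack the 6-OMe once the 5-OH is free. Partial debenzylation is tolerable, because step 10 removes these groups anyway.
- Fallback: it sets out from 19 and comes back at 22, inverting the order of deprotection and using a protic rather than a Lewis-acid demethylation.
- Hydrogenolyse 19 (H2, Pd/C, THF–MeOH) to 2-(3,4-dihydroxyphenyl)-5,6,7,8-tetramethoxy-4H-chromen-4-one F6.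
- Reflux F6 in 3 M HCl/EtOH. Only the peri 5-OMe, activated by the protonated C4 carbonyl, is cleaved, and 22 forms directly.

## Further compounds
F1 | step 4 | dimethyl (2,3,4,5-tetramethoxyphenyl)boronate | COB(OC)c1cc(OC)c(OC)c(OC)c1OC
F2 | step 4 | (2,3,4,5-tetramethoxyphenyl)boronic acid | COc1cc(B(O)O)c(OC)c(OC)c1OC
F3 | step 7 | 3,4-bis(benzyloxy)benzoic acid | OC(=O)c1ccc(OCc2ccccc2)c(OCc2ccccc2)c1
F4 | step 7 | 3,4-bis(benzyloxy)benzoyl chloride | ClC(=O)c1ccc(OCc2ccccc2)c(OCc2ccccc2)c1
F5 | step 7 | 1-[3,4-bis(benzyloxy)phenyl]-3-(2-hydroxy-3,4,5,6-tetramethoxyphenyl)propane-1,3-dione | COc1c(O)c(C(=O)CC(=O)c2ccc(OCc3ccccc3)c(OCc3ccccc3)c2)c(OC)c(OC)c1OC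
F6 | step 9 | 2-(3,4-dihydroxyphenyl)-5,6,7,8-tetramethoxy-4H-chromen-4-one | COc1c(OC)c(OC)c2c(=O)cc(-c3ccc(O)c(O)c3)oc2c1OC
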